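**Retrosynthetic overview** (ring A = cyclohexadiene, ring B = seven-membered enol lactone, ring C = benzene, ring D = quinone, ring E = thiazine S,S-dioxide)
1. Target 27 ⇐ naphthol 25 (ring D at the 1-naphthol level, ring E complete) by Boc/SiMe3 removal and Teuber oxidation.
2. 25 ⇐ acyclic α-bromo β-keto sulfone 24, cutting two bonds at once: the bond from the ring C carbon para to the lactone carbonyl carbon to the quinone C=O carbon that neighbours the N-bearing carbon, and the C(N)=C(S) bond shared by rings D and E. Enabling feature: the S-bearing quinone carbon lies between C=O and SO2 (radical-stabilised methine of a β-keto sulfone), the ring nitrogen four atoms away can carry the other two carbons as a silyl ynamide, and ring C has a free ortho C–H.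
3. 24 ⇐ bromo ketone 15 + ynamide sulfinate 22 (sulfone by S-alkylation); 15 ⇐ aryl bromide 12 (Stille coupling, bromination).
4. Ring B of 12 ⇐ aldehyde acid 11 (dienolate O-acylation); ring A ⇐ Yamada–Otani annulation of 2-arylpropanal 4 with pent-1-en-3-one (sets the quaternary carbon), then vinyl cuprate/enol triflate, ozonolysis, triflate reduction.
5. Ring order: C (bought) → A → B → E and D together in the key step → quinone oxidation state last.

Key step: step 14

Assumption: in step 3 the L-proline-derived catalyst is taken to give the (S)-4-aryl-4-methylcyclohexenone, as with simple 2-arylpropanals, so the D-proline-derived catalyst is used; the ring carbon that carries vinyl/formyl in 8–11 is carried as an epimer mixture because it becomes sp2 in step 7.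

**Step 1**
Reactants: 1 5-bromo-2-iodobenzoic acid
Product: 2 tert-butyl 5-bromo-2-iodobenzoate
Conditions: tert-butyl 2,2,2-trichloroacetimidate (2 equiv), BF3·OEt2 (cat.), CH2Cl2/cyclohexane, 0 °C → rt
Reagents that add atoms: tert-butyl 2,2,2-trichloroacetimidate, CC(C)(C)OC(=N)C(Cl)(Cl)Cl
Why: Acid-catalysed tert-butylation of the carboxylic acid by a trichloroacetimidate (imidate esterification) should give an ester that is inert to the base, cuprate and palladium steps that follow and is later removed by acid.

**Step 2**
Reactants: 2 tert-butyl 5-bromo-2-iodobenzoate; 3 propanal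
Product: 4 tert-butyl 5-bromo-2-(1-oxopropan-2-yl)benzoate (racemic)
Conditions: Pd(OAc)2 (3 mol %), rac-BINAP (4.5 mol %), Cs2CO3 (1.3 equiv), propanal (2 equiv), 1,4-dioxane, sealed tube, 70 °C
Reagents that add atoms: none
Why: Pd-catalysed α-arylation of an aldehyde enolate, in which oxidative addition should occur at the C–I bond ortho to the ester in preference to the C–Br bond; the benzylic stereocenter is formed racemic, which is of no account because it is re-enolised in step 3.

**Step 3**
Reactants: 4 tert-butyl 5-bromo-2-(1-oxopropan-2-yl)benzoate; 5 pent-1-en-3-one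
Product: 7 tert-butyl 5-bromo-2-[(1R)-1,3-dimethyl-4-oxocyclohex-2-en-1-yl]benzoate, via keto aldehyde 6 (not isolated)
Conditions: (R)-N-[(4-dodecylphenyl)sulfonyl]pyrrolidine-2-carboxamide (20 mol %), 5 (2 equiv), ClCH2CH2Cl, rt; then LiOH·H2O, i-PrOH, rt
Reagents that add atoms: none
Why: Yamada–Otani condensation (enamine Michael addition then intramolecular aldol condensation, a Robinson-type annulation): the prolinamide forms the (E)-enamine of 4 and its acidic sulfonamide N–H binds the enone and delivers it to one enamine face, which should set the quaternary carbon (S in 6, R in 7 through the priority change only), and base then closes ring A.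

**Step 4**
Reactants: 7 tert-butyl 5-bromo-2-[(1R)-1,3-dimethyl-4-oxocyclohex-2-en-1-yl]benzoate
Product: 8 tert-butyl 5-bromo-2-[(1R,2RS)-2-ethenyl-1,3-dimethyl-4-(trifluoromethylsulfonyloxy)cyclohex-3-en-1-yl]benzoate
Conditions: CH2=CHMgBr (3 equiv), CuI (1.5 equiv), THF, −78 → −30 °C; then N-(5-chloropyridin-2-yl)bis(trifluoromethanesulfonimide), −78 °C → rt
Reagents that add atoms: vinylmagnesium bromide, C=C[Mg]Br; N-(5-chloropyridin-2-yl)bis(trifluoromethanesulfonimide), FC(F)(F)S(=O)(=O)N(c1ccc(Cl)cn1)S(=O)(=O)C(F)(F)F
Why: Conjugate addition of a vinyl cuprate to the enone and O-sulfonylation of the regiodefined enolate by an N-aryl triflimide should fix the position of the later ring double bond; the new vinyl-bearing stereocenter (expected mainly trans to the aryl group) becomes sp2 in step 7 and is carried as a mixture.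

**Step 5**
Reactants: 8 tert-butyl 5-bromo-2-[(1R,2RS)-2-ethenyl-1,3-dimethyl-4-(trifluoromethylsulfonyloxy)cyclohex-3-en-1-yl]benzoate
Product: 9 tert-butyl 5-bromo-2-[(1R,2RS)-2-formyl-1,3-dimethyl-4-(trifluoromethylsulfonyloxy)cyclohex-3-en-1-yl]benzoate
Conditions: O3, CH2Cl2/MeOH, −78 °C (Sudan red end point); then Me2S, −78 °C → rt
Reagents that add atoms: ozone, [O-][O+]=O
Why: Ozonolysis with reductive work-up should cleave only the monosubstituted vinyl group, since the enol triflate double bond and the arene are electron-poor.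

**Step 6**
Reactants: 9 tert-butyl 5-bromo-2-[(1R,2RS)-2-formyl-1,3-dimethyl-4-(trifluoromethylsulfonyloxy)cyclohex-3-en-1-yl]benzoate
Product: 10 tert-butyl 5-bromo-2-[(1R,2RS)-2-formyl-1,3-dimethylcyclohex-3-en-1-yl]benzoate
Conditions: Pd(OAc)2 (5 mol %), PPh3 (10 mol %), HCO2H (2 equiv), n-Bu3N (3 equiv), DMF, 60 °C
Reagents that add atoms: none
Why: Palladium-catalysed formate reduction of an alkenyl triflate (oxidative addition, formate decarboxylation, reductive elimination), in which zerovalent palladium with PPh3 should insert into the alkenyl C–OTf bond well before the unactivated aryl C–Br bond.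

**Step 7**
Reactants: 10 tert-butyl 5-bromo-2-[(1R,2RS)-2-formyl-1,3-dimethylcyclohex-3-en-1-yl]benzoate
Product: 12 (11aS)-3-bromo-8,11a-dimethyl-10,11-dihydrodibenzo[c,e]oxepin-5(11aH)-one, via aldehyde acid 11 (not isolated)
Conditions: CF3CO2H/CH2Cl2 (1:4), 0 °C; concentrate; then 2-chloro-1-methylpyridinium iodide (1.5 equiv), Et3N (4 equiv), CH2Cl2 (0.005 M), 40 °C
Reagents that add atoms: none
Why: Acidolysis of the tert-butyl ester then enol lactonisation, in which the acid is activated as its 2-acyloxypyridinium salt and amine-mediated enolisation at the only α-hydrogen gives the dienolate with the ring double bond already in place, which should be O-acylated at high dilution to close seven-membered ring B; no stereocenter is formed and the descriptor of the quaternary carbon changes from R to S only through the priority rules.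

**Step 8**
Reactants: 12 (11aS)-3-bromo-8,11a-dimethyl-10,11-dihydrodibenzo[c,e]oxepin-5(11aH)-one; 13 tributyl(1-ethoxyethenyl)stannane
Product: 15 (11aS)-3-(bromoacetyl)-8,11a-dimethyl-10,11-dihydrodibenzo[c,e]oxepin-5(11aH)-one, via aryl enol ether 14 (not isolated)
Conditions: Pd(PPh3)4 (5 mol %), toluene, 100 °C; then N-bromosuccinimide (1.0 equiv), THF/H2O (10:1), −20 °C
Reagents that add atoms: N-bromosuccinimide, O=C1CCC(=O)N1Br; water, O
Why: Stille coupling of the aryl bromide with the α-alkoxyvinyl stannane, then bromination of the enol ether and hydrolysis of the bromo oxocarbenium ion, should give the α-bromo ketone; the enol ether is far more nucleophilic than the dienol ester, which one equivalent of N-bromosuccinimide at low temperature should spare.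

**Step 9**
Reactants: 16 tert-butyl (2-bromoethyl)carbamate; 17 pyridine-2-thiol
Product: 18 tert-butyl [2-(pyridin-2-ylsulfanyl)ethyl]carbamate
Conditions: K2CO3 (1.5 equiv), DMF, rt
Reagents that add atoms: none
Why: S-Alkylation of the thiolate of pyridine-2-thiol by the primary bromide (SN2) should be clean.

**Step 10**
Reactants: 18 tert-butyl [2-(pyridin-2-ylsulfanyl)ethyl]carbamate
Product: 19 tert-butyl [2-(pyridin-2-ylsulfonyl)ethyl]carbamate
Conditions: (NH4)6Mo7O24·4H2O (5 mol %), 30 % H2O2 (4 equiv), EtOH, 0 °C → rt
Reagents that add atoms: hydrogen peroxide, OO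
Why: Molybdate-catalysed peroxide oxidation of the sulfide to the sulfone, in which the electron-poor pyridine nitrogen should not be oxidised.

**Step 11**
Reactants: 19 tert-butyl [2-(pyridin-2-ylsulfonyl)ethyl]carbamate; 20 (bromoethynyl)trimethylsilane
Product: 21 tert-butyl [2-(pyridin-2-ylsulfonyl)ethyl][(trimethylsilyl)ethynyl]carbamate
Conditions: KN(SiMe3)2 (1.0 equiv), CuI (1.0 equiv), pyridine/THF, 0 °C → rt; then 20 (2 equiv), rt
Reagents that add atoms: none
Why: Copper-mediated N-alkynylation of the potassium carbamate with a 1-bromoalkyne (ynamide synthesis through a copper amide), with one equivalent of base so that only the N–H is deprotonated.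

**Step 12**
Reactants: 21 tert-butyl [2-(pyridin-2-ylsulfonyl)ethyl][(trimethylsilyl)ethynyl]carbamate; 15 (11aS)-3-(bromoacetyl)-8,11a-dimethyl-10,11-dihydrodibenzo[c,e]oxepin-5(11aH)-one
Product: 23 ynamide β-keto sulfone, via sodium sulfinate 22 (not isolated)
Conditions: NaSEt (0.95 equiv), THF, 0 °C → rt; then 15 (0.9 equiv), DMF, rt
Reagents that add atoms: none
Why: Nucleophilic aromatic substitution by ethanethiolate at C-2 of the 2-pyridyl sulfone should release the alkanesulfinate, whose soft sulfur then displaces the α-bromide of 15 (sulfinate S-alkylation) under neutral conditions that the enol lactone and the ynamide tolerate.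

**Step 13**
Reactants: 23 ynamide β-keto sulfone
Product: 24 ynamide α-bromo β-keto sulfone (epimers at CHBr)
Conditions: NaH (1.0 equiv), THF, 0 °C; then N-bromosuccinimide (1.0 equiv), −78 °C
Reagents that add atoms: N-bromosuccinimide, O=C1CCC(=O)N1Br
Why: Electrophilic α-bromination of the preformed sodium enolate of the β-keto sulfone (the most acidic site) at low temperature, where dienol ester and ynamide should not react; the CHBr stereocenter is formed as a mixture and is destroyed in step 14.

**Step 14**
Reactants: 24 ynamide α-bromo β-keto sulfone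
Product: 25 N-Boc C-silyl thiazino-naphthol
Conditions: fac-Ir(ppy)3 (1 mol %), 2,6-lutidine (1.5 equiv), degassed DMF (0.005 M), blue LEDs (450 nm), rt
Reagents that add atoms: none
Why: Proposed new method: the excited trivalent iridium complex reduces the activated C–Br bond of 24 to the electrophilic α-keto-α-sulfonyl radical, which adds to the nitrogen-bearing ynamide carbon; the resulting α-silyl vinyl radical attacks the ortho C–H carbon of the aroyl ring, and oxidation of the cyclohexadienyl radical by the tetravalent iridium, loss of H+ to 2,6-lutidine and enolisation should give naphthol 25 with net loss of HBr. The closest known reaction types are the photoredox [4+2] benzannulation of 2-bromo-1-aryl-1,3-dicarbonyl compounds with alkynes to 1-naphthols and radical exo-dig cyclisations onto the nitrogen-bearing carbon of ynamides that end by attack on an arene; the tethered version on an α-bromo β-keto sulfone is what is new. The thiazine ring closes by 6-exo-dig radical cyclisation over the S–CH2–CH2–N tether and the carbocycle by six-membered homolytic aromatic substitution (6-endo with respect to the arene bond). No stereocenter is formed: the CHBr centre is destroyed and the quaternary carbon is remote. The step needs attack at the nitrogen-bearing carbon instead of 7-endo attack, which the four-atom tether and the bulky, radical-stabilising SiMe3 group on the distal alkyne carbon should secure, and it needs arylation at the ortho carbon para to the lactone carbonyl carbon and not at the one flanked by it, which sterics should secure. Ring closure must also outrun intermolecular addition of the radical to the dienol ester, which the high dilution should secure.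

**Step 15**
Reactants: 25 N-Boc C-silyl thiazino-naphthol
Product: 27 target thiazinoquinone, via amino naphthol 26 (not isolated)
Conditions: CF3CO2H/CH2Cl2 (1:4), 0 °C; concentrate; then K2[ON(SO3)2] (2.5 equiv), KH2PO4 buffer, acetone/H2O, 0 °C → rt
Reagents that add atoms: potassium nitrosodisulfonate K2[ON(SO3)2], [O]N(S(=O)(=O)[O-])S(=O)(=O)[O-].[K+].[K+]
Why: Acidolysis removes the Boc group and ipso-protodesilylates the silyl group para to the hydroxyl, and Teuber oxidation of the 1-naphthol at its free para position by the nitrosodisulfonate radical should give the para-quinone, a vinylogous amide stabilised by the ring nitrogen; no stereocenter is touched.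

**Compound list**
1 | 5-bromo-2-iodobenzoic acid | OC(=O)c1cc(Br)ccc1I | starting material
2 | tert-butyl 5-bromo-2-iodobenzoate | CC(C)(C)OC(=O)c1cc(Br)ccc1I | intermediate
3 | propanal | CCC=O | starting material
4 | tert-butyl 5-bromo-2-(1-oxopropan-2-yl)benzoate (racemic) | CC(C=O)c1ccc(Br)cc1C(=O)OC(C)(C)C | intermediate
5 | pent-1-en-3-one | CCC(=O)C=C | starting material
6 | tert-butyl 5-bromo-2-[(2S)-2-methyl-1,5-dioxoheptan-2-yl]benzoate (keto aldehyde, not isolated) | CCC(=O)CC[C@](c1ccc(Br)cc1C(=O)OC(C)(C)C)(C)C=O | intermediate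
7 | tert-butyl 5-bromo-2-[(1R)-1,3-dimethyl-4-oxocyclohex-2-en-1-yl]benzoate | O=C1CC[C@](c2ccc(Br)cc2C(=O)OC(C)(C)C)(C)C=C1C | intermediate
8 | tert-butyl 5-bromo-2-[(1R,2RS)-2-ethenyl-1,3-dimethyl-4-(trifluoromethylsulfonyloxy)cyclohex-3-en-1-yl]benzoate | C1C[C@](c2ccc(Br)cc2C(=O)OC(C)(C)C)(C)C(C=C)C(C)=C1OS(=O)(=O)C(F)(F)F | intermediate
9 | tert-butyl 5-bromo-2-[(1R,2RS)-2-formyl-1,3-dimethyl-4-(trifluoromethylsulfonyloxy)cyclohex-3-en-1-yl]benzoate | C1C[C@](c2ccc(Br)cc2C(=O)OC(C)(C)C)(C)C(C=O)C(C)=C1OS(=O)(=O)C(F)(F)F | intermediate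
10 | tert-butyl 5-bromo-2-[(1R,2RS)-2-formyl-1,3-dimethylcyclohex-3-en-1-yl]benzoate | C1C[C@](c2ccc(Br)cc2C(=O)OC(C)(C)C)(C)C(C=O)C(C)=C1 | intermediate
11 | 5-bromo-2-[(1R,2RS)-2-formyl-1,3-dimethylcyclohex-3-en-1-yl]benzoic acid (aldehyde acid, not isolated) | C1C[C@](c2ccc(Br)cc2C(=O)O)(C)C(C=O)C(C)=C1 | intermediate
12 | (11aS)-3-bromo-8,11a-dimethyl-10,11-dihydrodibenzo[c,e]oxepin-5(11aH)-one (rings A, B, C; C-5 lactone carbonyl, O-6, C-7 enol CH) | CC1=CCC[C@]2(C)C1=COC(=O)c1cc(Br)ccc12 | intermediate
13 | tributyl(1-ethoxyethenyl)stannane | CCCC[Sn](CCCC)(CCCC)C(=C)OCC | starting material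
14 | (11aS)-3-(1-ethoxyethenyl)-8,11a-dimethyl-10,11-dihydrodibenzo[c,e]oxepin-5(11aH)-one (aryl enol ether, not isolated) | CC1=CCC[C@]2(C)C1=COC(=O)c1cc(C(=C)OCC)ccc12 | intermediate
15 | (11aS)-3-(bromoacetyl)-8,11a-dimethyl-10,11-dihydrodibenzo[c,e]oxepin-5(11aH)-one | CC1=CCC[C@]2(C)C1=COC(=O)c1cc(C(=O)CBr)ccc12 | intermediate
16 | tert-butyl (2-bromoethyl)carbamate | CC(C)(C)OC(=O)NCCBr | starting material
17 | pyridine-2-thiol | Sc1ccccn1 | starting material
18 | tert-butyl [2-(pyridin-2-ylsulfanyl)ethyl]carbamate | CC(C)(C)OC(=O)NCCSc1ccccn1 | intermediate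
19 | tert-butyl [2-(pyridin-2-ylsulfonyl)ethyl]carbamate | CC(C)(C)OC(=O)NCCS(=O)(=O)c1ccccn1 | intermediate
20 | (bromoethynyl)trimethylsilane | C[Si](C)(C)C#CBr | starting material
21 | tert-butyl [2-(pyridin-2-ylsulfonyl)ethyl][(trimethylsilyl)ethynyl]carbamate | CC(C)(C)OC(=O)N(CCS(=O)(=O)c1ccccn1)C#C[Si](C)(C)C | intermediate
22 | sodium 2-{(tert-butoxycarbonyl)[(trimethylsilyl)ethynyl]amino}ethanesulfinate (not isolated) | CC(C)(C)OC(=O)N(CCS(=O)[O-])C#C[Si](C)(C)C.[Na+] | intermediate
23 | ynamide β-keto sulfone: tert-butyl N-[2-({2-[(11aS)-8,11a-dimethyl-5-oxo-5,10,11,11a-tetrahydrodibenzo[c,e]oxepin-3-yl]-2-oxoethyl}sulfonyl)ethyl]-N-[(trimethylsilyl)ethynyl]carbamate | CC1=CCC[C@]2(C)C1=COC(=O)c1cc(C(=O)CS(=O)(=O)CCN(C(=O)OC(C)(C)C)C#C[Si](C)(C)C)ccc12 | intermediate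
24 | ynamide α-bromo β-keto sulfone: 23 with Br on the carbon between C=O and SO2 (RS at that carbon, S at the quaternary carbon) | CC1=CCC[C@]2(C)C1=COC(=O)c1cc(C(=O)C(Br)S(=O)(=O)CCN(C(=O)OC(C)(C)C)C#C[Si](C)(C)C)ccc12 | intermediate
25 | N-Boc C-silyl thiazino-naphthol: pentacycle with ring D as 1-naphthol (OH on the ring D carbon next to the sulfonyl-bearing carbon, SiMe3 on the ring D carbon next to the N-bearing carbon), N-Boc thiazine S,S-dioxide ring E, S at the quaternary carbon | CC1=CCC[C@]2(C)C1=COC(=O)c1cc3c(O)c4c(N(C(=O)OC(C)(C)C)CCS4(=O)=O)c([Si](C)(C)C)c3cc12 | intermediate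
26 | amino naphthol: 25 without Boc and SiMe3 (not isolated) | CC1=CCC[C@]2(C)C1=COC(=O)c1cc3c(O)c4c(NCCS4(=O)=O)cc3cc12 | intermediate
27 | target thiazinoquinone CNP0348176.1, (S) at the quaternary carbon | CC1=CCC[C@]2(C)C1=COC(=O)c1cc3c(cc12)C(=O)C1=C(C3=O)S(=O)(=O)CCN1 | target

**Step count and risks**
Total steps: 15. Longest linear sequence: 12 steps (steps 1–8 and 12–15, from 1); steps 9–11 build the ynamide fragment in parallel.

Steps most likely to fail:

1. Step 14 (proposed new method). The radical may attack the silyl-bearing alkyne carbon in the 7-endo mode, may be reduced back to the C–H compound, or may add to the dienol ester of a second molecule before it cyclises. Fallback, from 15 back to 27, with an intermolecular, polarity-matched annulation and closure of ring E by N–C bond formation: bromo ketone 15 is S-alkylated (DMF, rt) with sodium 2-[(tert-butoxycarbonyl)amino]ethanesulfinate F1 (from commercial hypotaurine, Boc2O, NaOH) to β-keto sulfone F2, and NaH/N-bromosuccinimide gives bromide F3. Irradiation of F3 with fac-Ir(ppy)3 and 2,6-lutidine in the presence of a large excess of ethynyltrimethylsilane, the known photoredox [4+2] naphthol synthesis from 2-bromo aroyl active-methylene compounds and terminal alkynes (the radical adds to the unsubstituted alkyne terminus and the α-silyl vinyl radical closes onto the arene), should give 2-sulfonyl-4-silyl-1-naphthol F4. CF3CO2H removes Boc and SiMe3 to give amino naphthol F5, and K2[ON(SO3)2] oxidises it to sulfonyl naphthoquinone F6, whose primary amine should add to the free quinone carbon next to the sulfonyl-bearing carbon (the N–C bond-forming half of the known hypotaurine–quinone condensation); reoxidation by excess oxidant returns to the route at 27.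

2. Step 7. The dienolate may be acylated at carbon (five-membered ketone) or between molecules, or base may move the ring double bond into conjugation so that enolisation takes place at the methyl group. Fallback, from 10 back to 12, forming the lactone C–O bond at the sp3 aldehyde carbon before the double bond exists: after acidolysis of 10 to 11, Ac2O/pyridine should close the pseudo-acid form to cyclic acylal F7 (the 7-acetoxy-7,7a-dihydro lactone), and elimination of acetic acid (Me3SiOTf, i-Pr2NEt, CH2Cl2, 0 °C, through the acyloxocarbenium ion and loss of the neighbouring ring proton) should give 12.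

3. Step 3. Facial selectivity of the enamine Michael addition may be poor with the ortho-substituted aryl aldehyde, or the hindered enamine may form slowly. Fallback, from 4 and 5 back to 7, by resolution instead of asymmetric catalysis: racemic annulation (pyrrolidine, AcOH, toluene; then KOH, MeOH) and separation of (±)-7 by preparative chromatography on a chiral stationary phase, the (S)-enone F8 being set aside and (R)-7 entering step 4.

**Further compounds**
F1 | step 14 | sodium 2-[(tert-butoxycarbonyl)amino]ethanesulfinate | CC(C)(C)OC(=O)NCCS(=O)[O-].[Na+]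
F2 | step 14 | β-keto sulfone: tert-butyl N-[2-({2-[(11aS)-8,11a-dimethyl-5-oxo-5,10,11,11a-tetrahydrodibenzo[c,e]oxepin-3-yl]-2-oxoethyl}sulfonyl)ethyl]carbamate | CC1=CCC[C@]2(C)C1=COC(=O)c1cc(C(=O)CS(=O)(=O)CCNC(=O)OC(C)(C)C)ccc12
F3 | step 14 | α-bromo derivative of F2 (Br on the carbon between C=O and SO2) | CC1=CCC[C@]2(C)C1=COC(=O)c1cc(C(=O)C(Br)S(=O)(=O)CCNC(=O)OC(C)(C)C)ccc12
F4 | step 14 | 2-sulfonyl-4-silyl-1-naphthol with N-Boc aminoethylsulfonyl side chain | CC1=CCC[C@]2(C)C1=COC(=O)c1cc3c(O)c(S(=O)(=O)CCNC(=O)OC(C)(C)C)cc([Si](C)(C)C)c3cc12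
F5 | step 14 | amino naphthol: F4 without Boc and SiMe3 | CC1=CCC[C@]2(C)C1=COC(=O)c1cc3c(O)c(S(=O)(=O)CCN)ccc3cc12
F6 | step 14 | 2-[(2-aminoethyl)sulfonyl]-1,4-naphthoquinone fused to rings A–C | CC1=CCC[C@]2(C)C1=COC(=O)c1cc3c(cc12)C(=O)C=C(C3=O)S(=O)(=O)CCN
F7 | step 7 | cyclic acylal: 7-acetoxy-3-bromo-8,11a-dimethyl-7,7a,10,11-tetrahydrodibenzo[c,e]oxepin-5(11aH)-one | CC1=CCC[C@]2(C)C1C(OC(C)=O)OC(=O)c1cc(Br)ccc12
F8 | step 3 | tert-butyl 5-bromo-2-[(1S)-1,3-dimethyl-4-oxocyclohex-2-en-1-yl]benzoate | O=C1CC[C@@](c2ccc(Br)cc2C(=O)OC(C)(C)C)(C)C=C1C
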